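Late in both earlier runs the monomer in chains stops climbing, although the two flasks stop at very different heights.

in all of them: free monomer 0.014 M

| flask | initiator | remark | time |
|---|---|---|---|
| north | 11 µM | run made earlier |  |
| south | 68 µM | run made earlier |  |
| blue | 20 µM |  | 40 h |
| grey | 40 µM |  | 40 h |
| amber | 80 µM |  | 40 h |

| run | time / h | monomer in chains / % |
|---|---|---|
| north | 3.00 | 3 |
| north | 5.00 | 4 |
| north | 8.00 | 5 |
| north | 12.0 | 5 |
| north | 15.0 | 3 |
| north | 25.0 | 3 |
| north | 40.0 | 6 |
| south | 3.00 | 10 |
| south | 5.00 | 15 |
| south | 8.00 | 19 |
| south | 12.0 | 26 |
| south | 15.0 | 25 |
| south | 25.0 | 28 |
| south | 40.0 | 27 |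

(readings scatter by 1.5 percentage points)

- the numbers in the tables scatter by 1.5 percentage points (one standard deviation)
- "hardly changes" means that all values lie within two and a half points (for a concentration: within two and a half percent of the largest)

- amount of monomer in chains at the end, in percent of the free monomer charged for blue, grey, amber, in this order
- the course of these numbers from the first flask to the last (falls all the way / rises, then falls / falls, then rises / rises all the way / hardly changes)

What do the late readings say? From 12.0 h on, south averages 26.5% and north 4.25%, and each is flat within the scatter.

What is the zero of the scale? It is the plain case of a single monomer in chains per initiator, which would put south at 0.486%. Read against that, the late readings of south give 54.5 monomers in chains per initiator charged and those of north 54.1.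

Can that count be carried to a larger charge? I would not carry it unchanged: the south readings put 26.5% of the charge in chains, and chains draw on that same charge of free monomer. So I read the plateau the way one reads a pseudo-first-order decay. Let y be the fraction of the charge not in chains at the plateau and c the initiator charge. The reach g is then minus ln y divided by c, and south gives 0.00453 µM⁻¹.

Does south's g survive a test on the other run? It gives north 4.86% in chains, against the 4.25% read there, a gap of 0.61 percentage points beside a scatter of 1.5 points per reading.

Where is it weak? At amber, whose charge is larger than south's, so that figure is an extension.

My reckoning gives 8.66%, 16.6% and 30.4%. The forecast says 9%, 17% and 30%, course rises all the way, and calls its logarithmic rule “first order in active chains with monomer depletion”. At blue it stands 0.34 points above mine.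

The flasks give 10.2%, 18.8% and 30.5%, course rises all the way.

    free monomer + initiator → living end + monomer in chains (k = 13.0 M⁻¹ h⁻¹)
    free monomer + living end → monomer in chains + living end, rate k2*[living end]*[free monomer] (k = 3600 M⁻¹ h⁻¹)
    initiator → spent initiator A (k = 0.240 h⁻¹)
    free monomer + initiator → spent initiator B (k = 1.40 M⁻¹ h⁻¹)
    free monomer + monomer in chains → side product (k = 20.0 M⁻¹ h⁻¹)

In blue at 40 h, side product, each one counted as two, holds 77.0% of the free monomer charged, while 12.8% is still free monomer. Reckoned back from the end values, amber gives a reach of 0.00455 µM⁻¹. Blue gives a reach of 0.00538 µM⁻¹, higher than amber's.

(The readings were generated by integration on assumed constants; scatter was added.)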